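**Retrosynthetic overview**
1. Names used: ring A is the 3-methoxy-4,5-dihydroxyphenyl ring, ring B the benzo ring, and ring C the 1,4-dioxane ring with O1, C2 (bears ring A, S), C3 (bears CH2OH, R) and O4. OMe sits on C5 and the (E)-3-hydroxypropenyl chain on C7.
2. Enabling feature: C3 of ring C carries a CH2OH next to O4, so O4–C3–CH2OH is the pattern left by a 6-exo-tet opening of a terminal epoxide by the ring B phenol oxygen O4. The cis C2/C3 relation equals an erythro 1-aryl-2,3-epoxypropan-1-ol after two SN2 inversions. O4 (para to the C7 chain) is the more acidic catechol oxygen of ring B and can be masked alone.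
3. Disconnections: (a) allylic alcohol and ring A catechol back to a cinnamate bis-pivalate (last step); (b) O4–C3 (epoxide opening) and O1–C2 (Mitsunobu) in one flask, back to epoxy alcohol 4 and phenol 6; (c) 4 from a Sharpless kinetic resolution of vinyl carbinol 3.
4. Rings A and B are bought, both as 5-hydroxyvanillin 1. Ring C is the only ring formed, in step 6.

Key step: step 6

Remark: read by the CIP rules, the given SMILES is the (2S,3R) isomer, with ring A and CH2OH cis on ring C. The route is built for this isomer, which is kept away from base once the para hydroxyl of ring A is free.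

Step 1
Reactants: 1 3,4-dihydroxy-5-methoxybenzaldehyde (5-hydroxyvanillin)
Product: 2 5-formyl-3-methoxy-1,2-phenylene bis(2,2-dimethylpropanoate)
Conditions: PivCl (2.4 equiv), Et3N (3 equiv), DMAP (0.1 equiv), CH2Cl2, 0 → 23 °C
Reagents that add atoms: pivaloyl chloride, CC(C)(C)C(=O)Cl
Why: DMAP-catalysed O-acylation masks the ring A catechol as hindered, electron-withdrawing pivalates that later hold back benzylic ionisation and come off in the final hydride step.

Step 2
Reactants: 2 bis-pivalate aldehyde
Product: 3 racemic 5-(1-hydroxyprop-2-en-1-yl)-3-methoxy-1,2-phenylene bis(2,2-dimethylpropanoate)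
Conditions: CH2=CHMgBr (1.05 equiv), THF, −78 °C; then pH 7 phosphate buffer at −78 °C
Reagents that add atoms: vinylmagnesium bromide, C=C[Mg]Br
Why: Grignard 1,2-addition to the activated aldehyde should be far faster at −78 °C than attack on the hindered aryl pivalates, and the racemic carbinol centre is sorted in step 3.

Step 3
Reactants: 3 racemic vinyl carbinol
Product: 4 5-{(R)-hydroxy[(2S)-oxiran-2-yl]methyl}-3-methoxy-1,2-phenylene bis(2,2-dimethylpropanoate) (erythro epoxy alcohol)
Conditions: Ti(OiPr)4 (0.15 equiv), D-(−)-DIPT (0.18 equiv), tBuOOH (0.45 equiv), 4 Å molecular sieves, CH2Cl2, −20 °C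
Reagents that add atoms: tert-butyl hydroperoxide, CC(C)(C)OO
Why: In this Sharpless kinetic resolution the catalyst formed from Ti(OiPr)4 and D-(−)-DIPT should epoxidise only the (S)-carbinol on the tartrate-dictated alkene face, which sets the epoxide carbon as S in the erythro relation (the untouched carbinol carbon is named R in 4 only because the CIP ranks change) and leaves the (R)-carbinol behind.

Step 4
Reactants: 1 3,4-dihydroxy-5-methoxybenzaldehyde
Product: 5 3-hydroxy-5-methoxy-4-(prop-2-en-1-yloxy)benzaldehyde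
Conditions: allyl bromide (1.05 equiv), NaHCO3 (1.2 equiv), DMF, 40 °C
Reagents that add atoms: allyl bromide, C=CCBr
Why: The hydroxyl para to the formyl group is the more acidic one, so a weak base forms only its phenoxide and the Williamson alkylation places the allyl group on the future O4 and leaves the future O1 free.

Step 5
Reactants: 5 4-O-allyl aldehyde
Product: 6 methyl (2E)-3-[3-hydroxy-5-methoxy-4-(prop-2-en-1-yloxy)phenyl]prop-2-enoate
Conditions: Ph3P=CHCO2Me (1.2 equiv), toluene, 80 °C
Reagents that add atoms: methyl (triphenylphosphoranylidene)acetate, COC(=O)C=P(c1ccccc1)(c1ccccc1)c1ccccc1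
Why: The Wittig olefination with a stabilised ylide tolerates the free phenol and should give the E cinnamate, as stabilised ylides do.

Step 6
Reactants: 4 erythro epoxy alcohol; 6 allyl-masked phenol cinnamate
Product: 9 methyl (2E)-3-{(2S,3R)-2-[3,4-bis(pivaloyloxy)-5-methoxyphenyl]-3-(hydroxymethyl)-5-methoxy-2,3-dihydro-1,4-benzodioxin-7-yl}prop-2-enoate, via Mitsunobu ether 7 (not isolated), via free phenol 8 (not isolated)
Conditions: PPh3 (1.2 equiv), DIAD (1.15 equiv), THF, 0 → 23 °C; then in the same flask Pd(PPh3)4 (5 mol %), HCO2H (1.5 equiv), Et3N (5 equiv), 23 → 55 °C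
Reagents that add atoms: none
Why: The Mitsunobu reagents turn the carbinol of 4 into its oxyphosphonium salt, and the only free phenol of 6 (the future O1) displaces it by SN2 to give 7, ionisation being held back by the two acyloxy groups on ring A and by the neighbouring epoxide; zerovalent palladium then ionises the allyl aryl ether, formate reduces the allyl fragment to propene (Tsuji-type deallylation), and the released phenol 8, as its triethylammonium phenoxide, attacks the internal epoxide carbon from the rear. The closest known reactions are Mitsunobu aryl ether formation on Sharpless epoxy alcohols and the base-induced cyclisation of 2-(oxiranylmethoxy)phenols to 2-hydroxymethyl-1,4-benzodioxanes. Ring C closes in the 6-exo-tet mode at O4–C3, and the epoxide oxygen stays on the terminal carbon as the CH2OH group. C2 becomes S by inversion of the R carbinol and C3 becomes R by inversion of the S epoxide carbon, so the erythro relation of 4 is carried stereospecifically into the cis relation of 9 without reliance on facial selectivity. The step needs O1 to bond before O4, which is secured by the non-migrating allyl mask on the more acidic oxygen. It also needs 6-exo over 7-endo attack, which is favoured by the smaller ring and by the known preference of such phenoxides for the internal carbon.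

Step 7
Reactants: 9 cis-benzodioxane cinnamate bis-pivalate
Product: 10 5-[(2S,3R)-3-(hydroxymethyl)-7-[(1E)-3-hydroxyprop-1-en-1-yl]-5-methoxy-2,3-dihydro-1,4-benzodioxin-2-yl]-3-methoxybenzene-1,2-diol
Conditions: iBu2AlH (10 equiv), CH2Cl2, −78 °C; then aq. KNaC4H4O6/NaH2PO4 (pH 6–7) under argon
Reagents that add atoms: none
Why: Hydride reduction with iBu2AlH takes the conjugated ester in the 1,2-sense to the E allylic alcohol and cleaves both aryl pivalates at low temperature, and the near-neutral work-up avoids the phenoxide-triggered retro-oxa-Michael opening through a quinone methide that could epimerise C2, so both stereocentres are kept.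

**Compound list**
1 | 3,4-dihydroxy-5-methoxybenzaldehyde (5-hydroxyvanillin) | COc1cc(C=O)cc(O)c1O | starting material
2 | 5-formyl-3-methoxy-1,2-phenylene bis(2,2-dimethylpropanoate) | COc1cc(C=O)cc(OC(=O)C(C)(C)C)c1OC(=O)C(C)(C)C | intermediate
3 | racemic 5-(1-hydroxyprop-2-en-1-yl)-3-methoxy-1,2-phenylene bis(2,2-dimethylpropanoate) | COc1cc(C(O)C=C)cc(OC(=O)C(C)(C)C)c1OC(=O)C(C)(C)C | intermediate
4 | 5-{(R)-hydroxy[(2S)-oxiran-2-yl]methyl}-3-methoxy-1,2-phenylene bis(2,2-dimethylpropanoate) | COc1cc([C@@H](O)[C@@H]2CO2)cc(OC(=O)C(C)(C)C)c1OC(=O)C(C)(C)C | intermediate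
5 | 3-hydroxy-5-methoxy-4-(prop-2-en-1-yloxy)benzaldehyde | C=CCOc1c(O)cc(C=O)cc1OC | intermediate
6 | methyl (2E)-3-[3-hydroxy-5-methoxy-4-(prop-2-en-1-yloxy)phenyl]prop-2-enoate | C=CCOc1c(O)cc(/C=C/C(=O)OC)cc1OC | intermediate
7 | methyl (2E)-3-{3-[(S)-[3,4-bis(pivaloyloxy)-5-methoxyphenyl][(2S)-oxiran-2-yl]methoxy]-5-methoxy-4-(prop-2-en-1-yloxy)phenyl}prop-2-enoate | COc1cc([C@H](Oc2cc(/C=C/C(=O)OC)cc(OC)c2OCC=C)[C@@H]3CO3)cc(OC(=O)C(C)(C)C)c1OC(=O)C(C)(C)C | intermediate
8 | methyl (2E)-3-{3-[(S)-[3,4-bis(pivaloyloxy)-5-methoxyphenyl][(2S)-oxiran-2-yl]methoxy]-4-hydroxy-5-methoxyphenyl}prop-2-enoate | COc1cc([C@H](Oc2cc(/C=C/C(=O)OC)cc(OC)c2O)[C@@H]3CO3)cc(OC(=O)C(C)(C)C)c1OC(=O)C(C)(C)C | intermediate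
9 | methyl (2E)-3-{(2S,3R)-2-[3,4-bis(pivaloyloxy)-5-methoxyphenyl]-3-(hydroxymethyl)-5-methoxy-2,3-dihydro-1,4-benzodioxin-7-yl}prop-2-enoate (cis) | COc1cc([C@@H]2Oc3cc(/C=C/C(=O)OC)cc(OC)c3O[C@@H]2CO)cc(OC(=O)C(C)(C)C)c1OC(=O)C(C)(C)C | intermediate
10 | 5-[(2S,3R)-3-(hydroxymethyl)-7-[(1E)-3-hydroxyprop-1-en-1-yl]-5-methoxy-2,3-dihydro-1,4-benzodioxin-2-yl]-3-methoxybenzene-1,2-diol | COc1cc([C@@H]2Oc3cc(/C=C/CO)cc(OC)c3O[C@@H]2CO)cc(O)c1O | target

Total step count: 7. Longest linear sequence: 5 steps (1 → 2 → 3 → 4 → 9 → 10).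

**Steps most likely to fail**

Step 6. The closure to the cis ring has to carry ring A or the epoxide methylene in an axial position, so opening at the terminal epoxide carbon (7-endo) or intermolecular opening may overtake the 6-exo closure. The fallback sets out from 7, isolated after the Mitsunobu stage, and comes back to the route at 10.
- The epoxide is first opened at its terminal carbon with pivalic acid (PivOH, Cs2CO3 cat., DMF, 60 °C) to the hydroxy pivalate F1.
- Deallylation (Pd(PPh3)4, HCO2H, Et3N, THF) gives the phenol alcohol F2.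
- An intramolecular Mitsunobu etherification (PPh3, DIAD, THF, 0 °C) closes the same O4–C3 bond with the same inversion. Because the terminal carbon is blocked, only the six-membered ring can form, giving the tripivalate F3.
- F3 is taken through the conditions of step 7, which also remove the third pivalate.

Step 3. The rate difference between the two enantiomers of this aryl vinyl carbinol may be too small, or the epoxy alcohol may be opened by isopropoxide on titanium during the slow reaction. The fallback sets out from 3 and comes back at 4.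
- Racemic 3 is resolved by enzymatic acyl transfer (immobilised Candida antarctica lipase B, vinyl acetate, MTBE, 30 °C). This should leave the (S)-vinyl carbinol F4 untouched and convert its enantiomer into the (R)-allylic acetate F5.
- After separation, F4 is epoxidised under hydroxyl direction (VO(acac)2 cat., tBuOOH, CH2Cl2, 0 °C). This reaction type favours the erythro epoxy alcohol for carbinols with an unsubstituted vinyl group and gives 4, the threo isomer being removed by chromatography.

Step 7. Once the para oxygen of ring A is bound to aluminium, Lewis-acid-assisted loss of the O1 aryloxide through a quinone methide may epimerise C2 or lead to reductive ring opening. The free catechol may also be oxidised by air in the work-up. The fallback sets out from 9 and comes back at 10.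
- The two pivalates are first removed by buffered hydrazinolysis (N2H4·AcOH, DMF, 23 °C) to the catechol ester F6.
- All three hydroxyl groups are silylated (TBSCl, imidazole, DMF) to the tris(silyl ether) F7.
- iBu2AlH (CH2Cl2, −78 °C) then only has to reduce the ester and gives the silylated allylic alcohol F8.
- Et3N·3HF (THF, 0 → 23 °C), a weakly acidic fluoride source, frees 10 without a phenoxide being present.

**Further compounds**
F1 | step 6 | methyl (2E)-3-{3-[(1S,2S)-1-[3,4-bis(pivaloyloxy)-5-methoxyphenyl]-2-hydroxy-3-(pivaloyloxy)propoxy]-5-methoxy-4-(prop-2-en-1-yloxy)phenyl}prop-2-enoate | COc1cc([C@H](Oc2cc(/C=C/C(=O)OC)cc(OC)c2OCC=C)[C@@H](O)COC(=O)C(C)(C)C)cc(OC(=O)C(C)(C)C)c1OC(=O)C(C)(C)C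
F2 | step 6 | methyl (2E)-3-{3-[(1S,2S)-1-[3,4-bis(pivaloyloxy)-5-methoxyphenyl]-2-hydroxy-3-(pivaloyloxy)propoxy]-4-hydroxy-5-methoxyphenyl}prop-2-enoate | COc1cc([C@H](Oc2cc(/C=C/C(=O)OC)cc(OC)c2O)[C@@H](O)COC(=O)C(C)(C)C)cc(OC(=O)C(C)(C)C)c1OC(=O)C(C)(C)C
F3 | step 6 | methyl (2E)-3-{(2S,3R)-2-[3,4-bis(pivaloyloxy)-5-methoxyphenyl]-5-methoxy-3-[(pivaloyloxy)methyl]-2,3-dihydro-1,4-benzodioxin-7-yl}prop-2-enoate | COc1cc([C@@H]2Oc3cc(/C=C/C(=O)OC)cc(OC)c3O[C@@H]2COC(=O)C(C)(C)C)cc(OC(=O)C(C)(C)C)c1OC(=O)C(C)(C)C
F4 | step 3 | 5-[(1S)-1-hydroxyprop-2-en-1-yl]-3-methoxy-1,2-phenylene bis(2,2-dimethylpropanoate) | COc1cc([C@@H](O)C=C)cc(OC(=O)C(C)(C)C)c1OC(=O)C(C)(C)C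
F5 | step 3 | 5-[(1R)-1-(acetyloxy)prop-2-en-1-yl]-3-methoxy-1,2-phenylene bis(2,2-dimethylpropanoate) | COc1cc([C@H](OC(C)=O)C=C)cc(OC(=O)C(C)(C)C)c1OC(=O)C(C)(C)C
F6 | step 7 | methyl (2E)-3-[(2S,3R)-2-(3,4-dihydroxy-5-methoxyphenyl)-3-(hydroxymethyl)-5-methoxy-2,3-dihydro-1,4-benzodioxin-7-yl]prop-2-enoate | COc1cc([C@@H]2Oc3cc(/C=C/C(=O)OC)cc(OC)c3O[C@@H]2CO)cc(O)c1O
F7 | step 7 | methyl (2E)-3-{(2S,3R)-2-[3,4-bis(tert-butyldimethylsilyloxy)-5-methoxyphenyl]-3-[(tert-butyldimethylsilyloxy)methyl]-5-methoxy-2,3-dihydro-1,4-benzodioxin-7-yl}prop-2-enoate | COc1cc([C@@H]2Oc3cc(/C=C/C(=O)OC)cc(OC)c3O[C@@H]2CO[Si](C)(C)C(C)(C)C)cc(O[Si](C)(C)C(C)(C)C)c1O[Si](C)(C)C(C)(C)C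
F8 | step 7 | (2E)-3-{(2S,3R)-2-[3,4-bis(tert-butyldimethylsilyloxy)-5-methoxyphenyl]-3-[(tert-butyldimethylsilyloxy)methyl]-5-methoxy-2,3-dihydro-1,4-benzodioxin-7-yl}prop-2-en-1-ol | COc1cc([C@@H]2Oc3cc(/C=C/CO)cc(OC)c3O[C@@H]2CO[Si](C)(C)C(C)(C)C)cc(O[Si](C)(C)C(C)(C)C)c1O[Si](C)(C)C(C)(C)C
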